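**Plan**
- Target: a (2S)-flavanone and a flavone joined through C3'–C3''' of their B rings; C2 of the flavanone is the only stereocentre.
- Cuts, in retrosynthetic order: the six O-benzyl groups; flavanone ring C at O1–C2 and C2–C3 (oxa-Michael and Knoevenagel, with a tert-butyl ester at C3 as traceless activator); the flavone C2–C1''' bond (Negishi); ring B of the flavanone half at C2'–C3' and C4'–C5'.
- Enabling feature: this ring B is a benzene with the C2 carbon on C1', the biaryl bond on C3' and oxygen on C4'. C1', C2', C5', C6' and the C1' substituent map onto C5, C6, C3, C4 and the ester of methyl coumalate. C3' and C4'–O map onto the ArCH=C(OSiMe3)2 unit of an arylacetic acid, whose aryl–CH2 bond is already the biaryl bond.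
- Forward order: ring B by [4+2] addition, CO2 loss and aromatisation; ester to aldehyde; a ready-made chromone (flavone rings A and C) joined at the bromide; flavanone ring C closed last. Both A rings come from 2,4,6-trihydroxyacetophenone.
- Stereochemistry: C2 (S) is set in the last ring closure by a cinchona thiourea catalyst; only acidic decarboxylation and neutral hydrogenolysis follow.

Key step: step 4

Remark on the chemistry: the thiourea of step 13, derived from quinidine or quinine, is defined as the pseudo-enantiomer that delivers the phenol to the alkylidene face that gives 2S. A first run shows which of the two this is.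

**Route**

Step 1
Reactants: 1 2-hydroxyphenylacetic acid
Product: 2 5-bromo-2-hydroxyphenylacetic acid
Conditions: Br2 (1.0 equiv), AcOH, 15 °C to rt
Reagents that add atoms: bromine, BrBr
Why: Electrophilic aromatic bromination in which the phenolic OH directs para, to C5, and one equivalent of bromine limits attack at the ortho position.

Step 2
Reactants: 2 5-bromo-2-hydroxyphenylacetic acid
Product: 4 2-[2-(benzyloxy)-5-bromophenyl]acetic acid, via benzyl ester 3 (not isolated)
Conditions: BnBr (2.3 equiv), K2CO3, DMF, 60 °C; then NaOH, MeOH–H2O, 60 °C; HCl to pH 2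
Reagents that add atoms: benzyl bromide, BrCc1ccccc1; sodium hydroxide, [Na+].[OH-]
Why: Williamson alkylation of phenoxide and carboxylate followed by saponification, which cleaves only the benzyl ester because the aryl benzyl ether is stable to hydroxide.

Step 3
Reactants: 4 2-[2-(benzyloxy)-5-bromophenyl]acetic acid
Product: 5 {2-[2-(benzyloxy)-5-bromophenyl]ethene-1,1-diyl}bis(oxy)bis(trimethylsilane), the bis(trimethylsilyl) ketene acetal
Conditions: LiN(SiMe3)2 (2.2 equiv), THF, −78 to 0 °C; Me3SiCl (2.5 equiv), −78 °C to rt; pentane, filtration under Ar, used crude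
Reagents that add atoms: chlorotrimethylsilane, C[Si](C)(C)Cl
Why: Double deprotonation to the enediolate and O,O-silylation is the standard preparation of bis(silyl) ketene acetals from carboxylic acids, and the hindered amide base at low temperature should leave the aryl bromide and the benzyl ether untouched.

Step 4
Reactants: 5 bis(trimethylsilyl) ketene acetal (1.5 equiv); 6 methyl coumalate (methyl 2-oxo-2H-pyran-5-carboxylate)
Product: 10 methyl 3-[2-(benzyloxy)-5-bromophenyl]-4-hydroxybenzoate, via bridged lactone cycloadduct 7 (not isolated), via cyclohexadiene ketal 8 (not isolated), via aryl trimethylsilyl ether 9 (not isolated)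
Conditions: toluene, 100 °C, sealed tube, Ar; then 1 M HCl, THF, rt
Reagents that add atoms: none
Why: The electron-poor pyranone acts as the 4π partner through C3–C6 and the electron-rich ketene acetal as the 2π partner in an asynchronous, Michael-like [4+2] addition, in which the ArCH carbon bonds to C6 and the acetal carbon to C3 to give the 2-oxabicyclo[2.2.2]octenone 7; retro-[4+2] loss of CO2 gives diene 8, 1,2-elimination of trimethylsilanol gives arene 9, and the acidic work-up frees phenol 10. The closest known reaction type is the inverse-electron-demand Diels–Alder, decarboxylation and aromatisation sequence of methyl coumalate with ketene acetals and enol ethers, which gives para-oxygenated benzoates. Ring B is closed by intermolecular cycloaddition, both C2'–C3' and C4'–C5' forming in one operation, and the lactone bridge is then excised, so no chain cyclisation is involved. No stereocentre survives, since the sp3 centres of 7 and 8 are lost on aromatisation and endo/exo and facial selectivity are therefore irrelevant. The step needs one regiochemistry (oxygen para to the ester, aryl ortho to that oxygen), which is secured because C6 of coumalate is the acceptor terminus (β to the C5 ester and vinylogous to the lactone carbonyl) and the aryl-bearing carbon is the only nucleophilic carbon of the ketene acetal. It also needs an inert aryl bromide and benzyl ether, which is secured by purely thermal conditions without metal or base.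

Step 5
Reactants: 10 methyl 3-[2-(benzyloxy)-5-bromophenyl]-4-hydroxybenzoate
Product: 11 methyl 4-(benzyloxy)-3-[2-(benzyloxy)-5-bromophenyl]benzoate
Conditions: BnBr (1.2 equiv), K2CO3, DMF, 50 °C
Reagents that add atoms: benzyl bromide, BrCc1ccccc1
Why: Williamson etherification of the acidic para-ester phenol, which gives both B-ring oxygens the same protecting group for one final deprotection.

Step 6
Reactants: 11 methyl 4-(benzyloxy)-3-[2-(benzyloxy)-5-bromophenyl]benzoate
Product: 12 {4-(benzyloxy)-3-[2-(benzyloxy)-5-bromophenyl]phenyl}methanol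
Conditions: i-Bu2AlH (2.5 equiv), CH2Cl2, −78 to 0 °C; aq. KNaC4H4O6
Reagents that add atoms: none
Why: Hydride reduction of the benzoate to the benzylic alcohol, with aryl bromide and benzyl ethers inert to the aluminium hydride at low temperature.

Step 7
Reactants: 12 {4-(benzyloxy)-3-[2-(benzyloxy)-5-bromophenyl]phenyl}methanol
Product: 13 4-(benzyloxy)-3-[2-(benzyloxy)-5-bromophenyl]benzaldehyde
Conditions: activated MnO2 (10 equiv), CH2Cl2, rt
Reagents that add atoms: none
Why: Selective oxidation of a benzylic alcohol by MnO2, which stops at the aldehyde and does not touch the benzyl ethers.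

Step 8
Reactants: 14 2,4,6-trihydroxyacetophenone
Product: 15 1-[2,4-bis(benzyloxy)-6-hydroxyphenyl]ethan-1-one
Conditions: BnBr (2.1 equiv), K2CO3, DMF, rt
Reagents that add atoms: benzyl bromide, BrCc1ccccc1
Why: Williamson benzylation of the two more nucleophilic phenols, the third being held back by its hydrogen bond to the acetyl carbonyl.

Step 9
Reactants: 15 1-[2,4-bis(benzyloxy)-6-hydroxyphenyl]ethan-1-one
Product: 17 5,7-bis(benzyloxy)-4H-chromen-4-one, via dimethylamino enone 16 (not isolated)
Conditions: Me2NCH(OMe)2 (2 equiv), toluene, 95 °C; then conc. HCl, CH2Cl2, rt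
Reagents that add atoms: N,N-dimethylformamide dimethyl acetal, COC(OC)N(C)C
Why: Enaminone formation at the acetyl methyl group followed by acid-promoted addition of the phenol and loss of dimethylamine is the standard chromone synthesis from 2'-hydroxyacetophenones, and benzyl ethers tolerate the acid.

Step 10
Reactants: 17 5,7-bis(benzyloxy)-4H-chromen-4-one (1.3 equiv); 13 4-(benzyloxy)-3-[2-(benzyloxy)-5-bromophenyl]benzaldehyde
Product: 19 4-(benzyloxy)-3-{2-(benzyloxy)-5-[5,7-bis(benzyloxy)-4-oxo-4H-chromen-2-yl]phenyl}benzaldehyde, via chromon-2-ylzinc chloride 18 (not isolated)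
Conditions: TMPZnCl·LiCl (2,2,6,6-tetramethylpiperidin-1-ylzinc chloride–lithium chloride, 1.25 equiv), THF, 25 °C; then 13, Pd(OAc)2 (3 mol%), SPhos (6 mol%), THF, 50 °C
Reagents that add atoms: none
Why: Directed zincation of the chromone at C2, its most acidic C–H (α to the ring oxygen) when no Lewis acid is added, followed by Negishi coupling with the aryl bromide under zerovalent palladium and SPhos, with the aryl aldehyde tolerated by the organozinc.

Step 11
Reactants: 15 1-[2,4-bis(benzyloxy)-6-hydroxyphenyl]ethan-1-one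
Product: 20 tert-butyl 3-[2,4-bis(benzyloxy)-6-hydroxyphenyl]-3-oxopropanoate
Conditions: LiN(SiMe3)2 (3.3 equiv), THF, −78 °C; Boc2O (1.1 equiv), −78 to 0 °C; aq. NH4Cl
Reagents that add atoms: di-tert-butyl dicarbonate, CC(C)(C)OC(=O)OC(=O)OC(C)(C)C
Why: C-acylation of the lithium phenoxide–enolate dianion of an ortho-hydroxyacetophenone, in which any aryl carbonate formed first should be transferred to carbon in Baker–Venkataraman fashion because aryloxide is the better leaving group.

Step 12
Reactants: 19 flavone aldehyde; 20 tert-butyl 3-[2,4-bis(benzyloxy)-6-hydroxyphenyl]-3-oxopropanoate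
Product: 21 tert-butyl 2-[2,4-bis(benzyloxy)-6-hydroxybenzoyl]-3-(4-(benzyloxy)-3-{2-(benzyloxy)-5-[5,7-bis(benzyloxy)-4-oxo-4H-chromen-2-yl]phenyl}phenyl)prop-2-enoate (E/Z mixture)
Conditions: piperidine (20 mol%), AcOH (20 mol%), 4 Å molecular sieves, toluene, rt
Reagents that add atoms: none
Why: Knoevenagel condensation of the β-ketoester with the aromatic aldehyde under piperidinium acetate catalysis, kept at room temperature to limit uncatalysed ring closure.

Step 13
Reactants: 21 alkylidene β-ketoester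
Product: 23 (2S)-5,7-bis(benzyloxy)-2-(4-(benzyloxy)-3-{2-(benzyloxy)-5-[5,7-bis(benzyloxy)-4-oxo-4H-chromen-2-yl]phenyl}phenyl)-2,3-dihydro-4H-chromen-4-one, via flavanone tert-butyl ester 22 (not isolated)
Conditions: 1-[3,5-bis(trifluoromethyl)phenyl]-3-(6'-methoxycinchonan-9-yl)thiourea (10 mol%; from 9-amino-9-deoxy-epi-quinidine or 9-amino-9-deoxy-epi-quinine, whichever delivers the (2S) product), toluene, −25 °C; then TsOH·H2O (1 equiv), 80 °C
Reagents that add atoms: none
Why: Enantioselective intramolecular oxa-Michael addition under bifunctional cinchona thiourea catalysis, in which the thiourea binds the β-ketoester and the quinuclidine guides the phenol to one face of the alkylidene to set C2 as S, after which acid removes the tert-butyl group and the β-keto acid decarboxylates, erasing the C3 centre.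

Step 14
Reactants: 23 (2S)-hexabenzyl ether
Product: 24 (2S)-2-{3-[5-(5,7-dihydroxy-4-oxo-4H-chromen-2-yl)-2-hydroxyphenyl]-4-hydroxyphenyl}-5,7-dihydroxy-2,3-dihydro-4H-chromen-4-one (CNP0184920.1)
Conditions: H2 (1 atm), 10% Pd/C, THF–MeOH, rt, stopped at full conversion
Reagents that add atoms: none
Why: Hydrogenolysis of the six aryl benzyl ethers under neutral conditions, which should leave the flavone double bond and both carbonyls intact at ambient pressure and cannot open the flavanone ring through a phenoxide, so C2 keeps its configuration.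

**Compound list**

1 | 2-hydroxyphenylacetic acid | OC(=O)Cc1ccccc1O | starting material
2 | 5-bromo-2-hydroxyphenylacetic acid | OC(=O)Cc1cc(Br)ccc1O | intermediate
3 | benzyl 2-[2-(benzyloxy)-5-bromophenyl]acetate | O=C(Cc1cc(Br)ccc1OCc1ccccc1)OCc1ccccc1 | intermediate
4 | 2-[2-(benzyloxy)-5-bromophenyl]acetic acid | OC(=O)Cc1cc(Br)ccc1OCc1ccccc1 | intermediate
5 | {2-[2-(benzyloxy)-5-bromophenyl]ethene-1,1-diyl}bis(oxy)bis(trimethylsilane) | C[Si](C)(C)OC(O[Si](C)(C)C)=Cc1cc(Br)ccc1OCc1ccccc1 | intermediate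
6 | methyl coumalate | COC(=O)C1=COC(=O)C=C1 | starting material
7 | methyl 7-[2-(benzyloxy)-5-bromophenyl]-3-oxo-8,8-bis(trimethylsilyloxy)-2-oxabicyclo[2.2.2]oct-5-ene-6-carboxylate (racemic, relative configuration not defined) | O=C1OC2C(c3cc(Br)ccc3OCc3ccccc3)C(O[Si](C)(C)C)(O[Si](C)(C)C)C1C=C2C(=O)OC | intermediate
8 | methyl 3-[2-(benzyloxy)-5-bromophenyl]-4,4-bis(trimethylsilyloxy)cyclohexa-1,5-diene-1-carboxylate (racemic) | COC(=O)C1=CC(c2cc(Br)ccc2OCc2ccccc2)C(O[Si](C)(C)C)(O[Si](C)(C)C)C=C1 | intermediate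
9 | methyl 3-[2-(benzyloxy)-5-bromophenyl]-4-(trimethylsilyloxy)benzoate | COC(=O)c1ccc(O[Si](C)(C)C)c(-c2cc(Br)ccc2OCc2ccccc2)c1 | intermediate
10 | methyl 3-[2-(benzyloxy)-5-bromophenyl]-4-hydroxybenzoate | COC(=O)c1ccc(O)c(-c2cc(Br)ccc2OCc2ccccc2)c1 | intermediate
11 | methyl 4-(benzyloxy)-3-[2-(benzyloxy)-5-bromophenyl]benzoate | COC(=O)c1ccc(OCc2ccccc2)c(-c2cc(Br)ccc2OCc2ccccc2)c1 | intermediate
12 | {4-(benzyloxy)-3-[2-(benzyloxy)-5-bromophenyl]phenyl}methanol | OCc1ccc(OCc2ccccc2)c(-c2cc(Br)ccc2OCc2ccccc2)c1 | intermediate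
13 | 4-(benzyloxy)-3-[2-(benzyloxy)-5-bromophenyl]benzaldehyde | O=Cc1ccc(OCc2ccccc2)c(-c2cc(Br)ccc2OCc2ccccc2)c1 | intermediate
14 | 2,4,6-trihydroxyacetophenone | CC(=O)c1c(O)cc(O)cc1O | starting material
15 | 1-[2,4-bis(benzyloxy)-6-hydroxyphenyl]ethan-1-one | CC(=O)c1c(O)cc(OCc2ccccc2)cc1OCc1ccccc1 | intermediate
16 | (E)-1-[2,4-bis(benzyloxy)-6-hydroxyphenyl]-3-(dimethylamino)prop-2-en-1-one | CN(C)/C=C/C(=O)c1c(O)cc(OCc2ccccc2)cc1OCc1ccccc1 | intermediate
17 | 5,7-bis(benzyloxy)-4H-chromen-4-one | O=c1ccoc2cc(OCc3ccccc3)cc(OCc3ccccc3)c12 | intermediate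
18 | [5,7-bis(benzyloxy)-4-oxo-4H-chromen-2-yl]zinc chloride (as its LiCl complex) | O=c1cc([Zn]Cl)oc2cc(OCc3ccccc3)cc(OCc3ccccc3)c12 | intermediate
19 | 4-(benzyloxy)-3-{2-(benzyloxy)-5-[5,7-bis(benzyloxy)-4-oxo-4H-chromen-2-yl]phenyl}benzaldehyde | O=Cc1ccc(OCc2ccccc2)c(-c2cc(-c3cc(=O)c4c(OCc5ccccc5)cc(OCc5ccccc5)cc4o3)ccc2OCc2ccccc2)c1 | intermediate
20 | tert-butyl 3-[2,4-bis(benzyloxy)-6-hydroxyphenyl]-3-oxopropanoate | CC(C)(C)OC(=O)CC(=O)c1c(O)cc(OCc2ccccc2)cc1OCc1ccccc1 | intermediate
21 | tert-butyl 2-[2,4-bis(benzyloxy)-6-hydroxybenzoyl]-3-(4-(benzyloxy)-3-{2-(benzyloxy)-5-[5,7-bis(benzyloxy)-4-oxo-4H-chromen-2-yl]phenyl}phenyl)prop-2-enoate (E/Z mixture) | CC(C)(C)OC(=O)C(=Cc1ccc(OCc2ccccc2)c(-c2cc(-c3cc(=O)c4c(OCc5ccccc5)cc(OCc5ccccc5)cc4o3)ccc2OCc2ccccc2)c1)C(=O)c1c(O)cc(OCc2ccccc2)cc1OCc1ccccc1 | intermediate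
22 | tert-butyl (2S)-5,7-bis(benzyloxy)-2-(4-(benzyloxy)-3-{2-(benzyloxy)-5-[5,7-bis(benzyloxy)-4-oxo-4H-chromen-2-yl]phenyl}phenyl)-4-oxo-3,4-dihydro-2H-chromene-3-carboxylate (C3 epimers and enol) | O=C1C(C(=O)OC(C)(C)C)[C@@H](c2ccc(OCc3ccccc3)c(-c3cc(-c4cc(=O)c5c(OCc6ccccc6)cc(OCc6ccccc6)cc5o4)ccc3OCc3ccccc3)c2)Oc2cc(OCc3ccccc3)cc(OCc3ccccc3)c21 | intermediate
23 | (2S)-5,7-bis(benzyloxy)-2-(4-(benzyloxy)-3-{2-(benzyloxy)-5-[5,7-bis(benzyloxy)-4-oxo-4H-chromen-2-yl]phenyl}phenyl)-2,3-dihydro-4H-chromen-4-one | O=C1C[C@@H](c2ccc(OCc3ccccc3)c(-c3cc(-c4cc(=O)c5c(OCc6ccccc6)cc(OCc6ccccc6)cc5o4)ccc3OCc3ccccc3)c2)Oc2cc(OCc3ccccc3)cc(OCc3ccccc3)c21 | intermediate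
24 | (2S)-2-{3-[5-(5,7-dihydroxy-4-oxo-4H-chromen-2-yl)-2-hydroxyphenyl]-4-hydroxyphenyl}-5,7-dihydroxy-2,3-dihydro-4H-chromen-4-one | O=C1C[C@@H](c2ccc(O)c(-c3cc(-c4cc(=O)c5c(O)cc(O)cc5o4)ccc3O)c2)Oc2cc(O)cc(O)c21 | target

**Count**

Total steps: 14. Longest linear sequence: 11 steps (steps 1 to 7, then 10, 12, 13 and 14, from 2-hydroxyphenylacetic acid).

**Steps most likely to fail**

Step 4. The hindered aryl-bearing ketene acetal may add to C6 in Mukaiyama–Michael fashion without closing the second bond, or may be desilylated or isomerised before it reacts, so that ring B does not form. The fallback keeps the coumalate ring synthesis but moves the aryl group onto the pyranone; it sets out from 6 and returns at 10. Bromination of 6 (Br2, CH2Cl2, then Et3N) should give methyl 3-bromo-2-oxo-2H-pyran-5-carboxylate F1. Suzuki–Miyaura coupling of F1 with [2-(benzyloxy)-5-bromophenyl]boronic acid (assumed to be purchasable; Pd(PPh3)4, K2CO3, toluene, 80 °C) should occur at the activated pyranone C–Br bond, which adds to zerovalent palladium much faster than the electron-rich aryl bromide, and give methyl 3-[2-(benzyloxy)-5-bromophenyl]-2-oxo-2H-pyran-5-carboxylate F2. Heating F2 in toluene with the unhindered 1,1-bis(trimethylsilyloxy)ethene F3 (from trimethylsilyl acetate, LiN(i-Pr)2, Me3SiCl) should join the CH2 terminus to C6 and the acetal carbon to the aryl-bearing C3. The bridged lactone F4 then loses CO2 to the diene F5, which loses trimethylsilanol to give 9 and, after the same work-up, 10. The positions ortho to oxygen in a 4-oxygenated benzoate are equivalent, so the same arene results.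

Step 10. The zinc amide may metallate C3 under the influence of the chelating 5-benzyloxy and carbonyl groups, or the 2-zincated chromone may transmetallate slowly and be lost to protonation or addition to the aldehyde. The fallback joins the two halves through boron and conjugate addition; it sets out from 12, bypasses step 7 and returns at 19. Borylation of 12 (B2(OH)4, Pd(OAc)2, XPhos, KOAc, EtOH, 80 °C) should give {4-(benzyloxy)-3-[2-(benzyloxy)-5-(hydroxymethyl)phenyl]phenyl}boronic acid F6. Hayashi–Miyaura 1,4-addition of F6 to chromone 17 ([Rh(OH)(cod)]2, dioxane–H2O, 60 °C) should give the racemic flavanone alcohol 5,7-bis(benzyloxy)-2-{4-(benzyloxy)-3-[2-(benzyloxy)-5-(hydroxymethyl)phenyl]phenyl}-2,3-dihydro-4H-chromen-4-one F7. 2-Iodoxybenzoic acid (IBX) in DMSO at 85 °C should then oxidise the benzylic alcohol to the aldehyde and dehydrogenate the chromanone to the chromone, giving 19.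

Step 13. Facial discrimination in the oxa-Michael closure may be poor because the 6'-benzyloxy group twists the aroyl unit. Uncatalysed closure may already occur during step 12, and reversible ring opening during the hot acidic decarboxylation may erode the enantiomeric purity. The fallback gives up catalytic control for a racemic closure and separation; it sets out from 19 and returns at 23. Claisen–Schmidt condensation of 19 with 15 (KOH, EtOH–THF, rt) should give the 2'-hydroxychalcone (E)-1-[2,4-bis(benzyloxy)-6-hydroxyphenyl]-3-(4-(benzyloxy)-3-{2-(benzyloxy)-5-[5,7-bis(benzyloxy)-4-oxo-4H-chromen-2-yl]phenyl}phenyl)prop-2-en-1-one F8. NaOAc in refluxing EtOH should close it to the racemic hexabenzyl flavanone F9. Preparative chromatography on an amylose tris(3,5-dimethylphenylcarbamate) phase should separate 23 from its (2R)-enantiomer F10, which can be returned to the NaOAc equilibration.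

**Further compounds**

F1 | step 4 | methyl 3-bromo-2-oxo-2H-pyran-5-carboxylate | COC(=O)C1=COC(=O)C(Br)=C1
F2 | step 4 | methyl 3-[2-(benzyloxy)-5-bromophenyl]-2-oxo-2H-pyran-5-carboxylate | COC(=O)C1=COC(=O)C(c2cc(Br)ccc2OCc2ccccc2)=C1
F3 | step 4 | 1,1-bis(trimethylsilyloxy)ethene | C=C(O[Si](C)(C)C)O[Si](C)(C)C
F4 | step 4 | methyl 4-[2-(benzyloxy)-5-bromophenyl]-3-oxo-8,8-bis(trimethylsilyloxy)-2-oxabicyclo[2.2.2]oct-5-ene-6-carboxylate (racemic) | O=C1OC2CC(O[Si](C)(C)C)(O[Si](C)(C)C)C1(c3cc(Br)ccc3OCc3ccccc3)C=C2C(=O)OC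
F5 | step 4 | methyl 5-[2-(benzyloxy)-5-bromophenyl]-4,4-bis(trimethylsilyloxy)cyclohexa-1,5-diene-1-carboxylate | COC(=O)C1=CCC(O[Si](C)(C)C)(O[Si](C)(C)C)C(c2cc(Br)ccc2OCc2ccccc2)=C1
F6 | step 10 | {4-(benzyloxy)-3-[2-(benzyloxy)-5-(hydroxymethyl)phenyl]phenyl}boronic acid | OCc1ccc(OCc2ccccc2)c(-c2cc(B(O)O)ccc2OCc2ccccc2)c1
F7 | step 10 | 5,7-bis(benzyloxy)-2-{4-(benzyloxy)-3-[2-(benzyloxy)-5-(hydroxymethyl)phenyl]phenyl}-2,3-dihydro-4H-chromen-4-one (racemic) | OCc1ccc(OCc2ccccc2)c(-c2cc(C3CC(=O)c4c(OCc5ccccc5)cc(OCc5ccccc5)cc4O3)ccc2OCc2ccccc2)c1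
F8 | step 13 | (E)-1-[2,4-bis(benzyloxy)-6-hydroxyphenyl]-3-(4-(benzyloxy)-3-{2-(benzyloxy)-5-[5,7-bis(benzyloxy)-4-oxo-4H-chromen-2-yl]phenyl}phenyl)prop-2-en-1-one | O=C(/C=C/c1ccc(OCc2ccccc2)c(-c2cc(-c3cc(=O)c4c(OCc5ccccc5)cc(OCc5ccccc5)cc4o3)ccc2OCc2ccccc2)c1)c1c(O)cc(OCc2ccccc2)cc1OCc1ccccc1
F9 | step 13 | racemic 5,7-bis(benzyloxy)-2-(4-(benzyloxy)-3-{2-(benzyloxy)-5-[5,7-bis(benzyloxy)-4-oxo-4H-chromen-2-yl]phenyl}phenyl)-2,3-dihydro-4H-chromen-4-one | O=C1CC(c2ccc(OCc3ccccc3)c(-c3cc(-c4cc(=O)c5c(OCc6ccccc6)cc(OCc6ccccc6)cc5o4)ccc3OCc3ccccc3)c2)Oc2cc(OCc3ccccc3)cc(OCc3ccccc3)c21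
F10 | step 13 | (2R)-5,7-bis(benzyloxy)-2-(4-(benzyloxy)-3-{2-(benzyloxy)-5-[5,7-bis(benzyloxy)-4-oxo-4H-chromen-2-yl]phenyl}phenyl)-2,3-dihydro-4H-chromen-4-one | O=C1C[C@H](c2ccc(OCc3ccccc3)c(-c3cc(-c4cc(=O)c5c(OCc6ccccc6)cc(OCc6ccccc6)cc5o4)ccc3OCc3ccccc3)c2)Oc2cc(OCc3ccccc3)cc(OCc3ccccc3)c21
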